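**Plan**

- Retrosynthesis: the C2 aldehyde is taken back to a C2 ethyl ester. The ring bond N1–C5 is then cut, which opens the pyrrole to ethyl (2Z,4E)-2-azidotetracosa-2,4-dienoate. The diene is cut at C2=C3 (azidoacetate condensation) and at C4=C5 (Wittig), leading to icosanal and icosan-1-ol.
- Enabling feature: in the pyrrole, N1 is bonded to the chain-bearing C5, and C2–C3–C4–C5 is a butadiene that already carries the carbonyl carbon on C2. The ring is therefore a 2-azido-2,4-dienoate closed between nitrogen and the diene terminus.
- Forward: the chain is joined by two olefinations (C20 + C2, then + C2N). The only ring, the pyrrole, closes in step 4 with loss of N2. The ester then goes to the aldehyde through the acid and the Weinreb amide.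
- Stereochemistry: the target has no stereocentre. The 4E geometry (stabilised ylide) and the 2Z geometry (condensation, nitrogen beside C4) are the only stereo-elements, and both vanish on aromatisation.

Key step: step 4

Assumption: icosan-1-ol, ylide 3 and ethyl azidoacetate (as its commercial solution) are bought; azides 5–7 are kept cold, dark and are not distilled.

**Step 1**
Reactants: 1 icosan-1-ol
Product: 2 icosanal
Conditions: TEMPO (10 mol%), PhI(OAc)2 (1.1 equiv), CH2Cl2, 25–30 °C
Reagents that add atoms: none
Why: The oxoammonium-mediated TEMPO/PhI(OAc)2 oxidation of an unhindered primary alcohol stops at the aldehyde in dry CH2Cl2 and runs at room temperature, where the waxy C20 alcohol stays in solution (a cryogenic Swern oxidation would not allow this).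

**Step 2**
Reactants: 2 icosanal; 3 (triphenylphosphoranylidene)acetaldehyde
Product: 4 (2E)-docos-2-enal
Conditions: 3 (1.05 equiv), toluene, 80 °C
Reagents that add atoms: 3 (triphenylphosphoranylidene)acetaldehyde, O=CC=P(c1ccccc1)(c1ccccc1)c1ccccc1
Why: Wittig olefination with the stabilised formyl ylide should give the E-enal, and the near-stoichiometric ylide charge together with the lower electrophilicity of the conjugated product should hold back a second homologation.

**Step 3**
Reactants: 4 (2E)-docos-2-enal; 5 ethyl azidoacetate
Product: 7 ethyl (2Z,4E)-2-azidotetracosa-2,4-dienoate, via ethyl (4E)-2-azido-3-hydroxytetracos-4-enoate 6 (not isolated)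
Conditions: NaOEt (4 equiv), 5 (4 equiv), EtOH–THF, −15 → 0 °C; then ice-water
Reagents that add atoms: 5 ethyl azidoacetate, CCOC(=O)CN=[N+]=[N-]
Why: In this Knoevenagel-type (Hemetsberger–Knittel) condensation the azidoacetate enolate adds 1,2 to the enal and aldolate 6 loses hydroxide (E1cB) to the conjugated azidodiene with the favoured 2Z geometry; the low temperature limits N2 loss from the azidoacetate anion and γ-deprotonation of the enal, and matching ethoxide to the ethyl ester avoids ester scrambling.

**Step 4**
Reactants: 7 ethyl (2Z,4E)-2-azidotetracosa-2,4-dienoate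
Product: 9 ethyl 5-nonadecyl-1H-pyrrole-2-carboxylate, via ethyl 2-nonadecyl-2H-pyrrole-5-carboxylate 8 (not isolated)
Conditions: ZnI2 (10 mol%), CH2Cl2, rt
Reagents that add atoms: none
Why: ZnI2 is expected to bind the azide of 7 as a Lewis acid and trigger loss of N2, leaving an electron-poor nitrogen on C2 (a zinc-bound vinyl nitrene equivalent in equilibrium with its 2H-azirine) next to the s-cis C2=C3–C4=C5 diene. That nitrogen should bond to the diene terminus C5 in a five-atom, 4π-electron electrocyclisation (5-endo-trig with respect to C4=C5), which forms N1–C5 and the only ring and gives 2H-pyrrole 8; a 1,5-hydrogen shift from C5 to N1 then gives aromatic 9. The closest known reaction type is the Hemetsberger-type conversion of 2-azido-2,4-dienoates into 2,5-disubstituted pyrrole-2-carboxylates, which is known thermally and at room temperature with ZnI2 or with dirhodium carboxylates such as Rh2(O2CC3F7)4 (divalent rhodium). The sp3 centre at C5 of 8 arises without control and is erased on aromatisation, so no stereocentre has to be set. What has to be secured is chemoselectivity: ring closure must outrun a stalled azirine, bimolecular decay of the nitrogen species and C–H insertion into the alkyl chain, and the 2Z geometry (nitrogen held beside C4), the conjugated diene and the room-temperature catalysis should see to that. Because C5 is the only diene terminus, no regioisomeric pyrrole can arise: the chain ends up on C5 and the ester stays on C2.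

**Step 5**
Reactants: 9 ethyl 5-nonadecyl-1H-pyrrole-2-carboxylate
Product: 10 5-nonadecyl-1H-pyrrole-2-carboxylic acid
Conditions: LiOH·H2O (5 equiv), THF–EtOH–H2O, 60 °C; then 1 M HCl to pH 3, 0 °C
Reagents that add atoms: lithium hydroxide, [Li+].[OH-]
Why: Saponification of the deactivated (vinylogous carbamate) pyrrole ester needs warming, which the base-stable pyrrole carboxylate tolerates, and cold, mild acidification avoids protodecarboxylation of the electron-rich acid.

**Step 6**
Reactants: 10 5-nonadecyl-1H-pyrrole-2-carboxylic acid
Product: 12 N-methoxy-N-methyl-5-nonadecyl-1H-pyrrole-2-carboxamide, via 1H-imidazol-1-yl(5-nonadecyl-1H-pyrrol-2-yl)methanone 11 (not isolated)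
Conditions: 1,1'-carbonyldiimidazole (1.2 equiv), THF, rt → 40 °C; then MeNH(OMe)·HCl (1.5 equiv), rt
Reagents that add atoms: N,O-dimethylhydroxylamine hydrochloride, CNOC.Cl; 1,1'-carbonyldiimidazole, O=C(n1ccnc1)n1ccnc1 (its imidazolyl group is carried in 11 only)
Why: Carbonyldiimidazole activation gives acyl imidazolide 11 with loss of CO2, and N,O-dimethylhydroxylamine displaces imidazole in a standard amide coupling to give the Weinreb amide; the pyrrole N–H is too weakly nucleophilic to compete without added strong base.

**Step 7**
Reactants: 12 N-methoxy-N-methyl-5-nonadecyl-1H-pyrrole-2-carboxamide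
Product: 13 5-nonadecyl-1H-pyrrole-2-carbaldehyde (CNP0218351.0)
Conditions: LiAlH4 (2.5 equiv), THF, −10 → 0 °C; then H2O, 15% aq. NaOH, H2O
Reagents that add atoms: none
Why: In this Weinreb amide reduction the first hydride removes the N–H proton and the next adds to the carbonyl to give a chelated tetrahedral aluminate that survives until aqueous work-up, so the reduction should stop at the aldehyde and avoid the labile 2-hydroxymethylpyrrole of an ester-to-alcohol route.

**Compound list**

1 | icosan-1-ol | CCCCCCCCCCCCCCCCCCCCO | starting material
2 | icosanal | CCCCCCCCCCCCCCCCCCCC=O | intermediate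
3 | (triphenylphosphoranylidene)acetaldehyde | O=CC=P(c1ccccc1)(c1ccccc1)c1ccccc1 | starting material
4 | (2E)-docos-2-enal | CCCCCCCCCCCCCCCCCCC/C=C/C=O | intermediate
5 | ethyl azidoacetate | CCOC(=O)CN=[N+]=[N-] | starting material
6 | ethyl (4E)-2-azido-3-hydroxytetracos-4-enoate (mixture of diastereomers, not isolated) | CCCCCCCCCCCCCCCCCCC/C=C/C(O)C(N=[N+]=[N-])C(=O)OCC | intermediate
7 | ethyl (2Z,4E)-2-azidotetracosa-2,4-dienoate | CCCCCCCCCCCCCCCCCCC/C=C/C=C(\N=[N+]=[N-])C(=O)OCC | intermediate
8 | ethyl 2-nonadecyl-2H-pyrrole-5-carboxylate (racemic, not isolated) | CCCCCCCCCCCCCCCCCCCC1C=CC(C(=O)OCC)=N1 | intermediate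
9 | ethyl 5-nonadecyl-1H-pyrrole-2-carboxylate | CCCCCCCCCCCCCCCCCCCc1ccc(C(=O)OCC)[nH]1 | intermediate
10 | 5-nonadecyl-1H-pyrrole-2-carboxylic acid | CCCCCCCCCCCCCCCCCCCc1ccc(C(=O)O)[nH]1 | intermediate
11 | 1H-imidazol-1-yl(5-nonadecyl-1H-pyrrol-2-yl)methanone (not isolated) | CCCCCCCCCCCCCCCCCCCc1ccc(C(=O)n2ccnc2)[nH]1 | intermediate
12 | N-methoxy-N-methyl-5-nonadecyl-1H-pyrrole-2-carboxamide | CCCCCCCCCCCCCCCCCCCc1ccc(C(=O)N(C)OC)[nH]1 | intermediate
13 | 5-nonadecyl-1H-pyrrole-2-carbaldehyde | CCCCCCCCCCCCCCCCCCCc1ccc(C=O)[nH]1 | target

**Step count and risks**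

Total step count: 7. Longest linear sequence: 7 steps (1 → 13; compounds 3 and 5 are bought).

Steps most likely to fail:

1. Step 3. What may go wrong: ethoxide removes a γ-proton of the enolisable enal and self-condensation follows; the azidoacetate anion loses N2 before it adds; the C22 enal is poorly soluble at low temperature; or the reaction stops at the aldol stage. Fallback: set out from 4 (with 5) and separate C–C bond formation from dehydration. The aldol addition is stopped cold (NaOEt, EtOH–THF, −30 °C, acetic acid quench, or DBU/LiCl in THF) and 6 is isolated. The hydroxyl is sulfonylated with MsCl/Et3N in CH2Cl2 at −20 °C to give ethyl (4E)-2-azido-3-(methylsulfonyloxy)tetracos-4-enoate F1. DBU then induces elimination, and the route is rejoined at 7.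

2. Step 4. What may go wrong: the reaction stalls at the 2H-azirine, or the nitrogen species decays bimolecularly because the alkyl-substituted diene terminus closes more slowly than an aryl-substituted one. Changing the catalyst to Rh2(O2CC3F7)4 or heating in toluene would only change the conditions. The fallback changes the ring construction. It sets out from 2: addition of [2-(1,3-dioxan-2-yl)ethyl]magnesium bromide in THF should give 1-(1,3-dioxan-2-yl)docosan-3-ol F2. Dess–Martin oxidation gives 1-(1,3-dioxan-2-yl)docosan-3-one F3. Paal–Knorr condensation with NH4OAc in aqueous acetic acid at 100 °C (acetal unmasked in the same pot) gives 2-nonadecyl-1H-pyrrole F4. Vilsmeier–Haack formylation (POCl3, DMF, 0 °C → rt; then aq. NaOAc) at the free α-position then rejoins the route directly at 13.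

3. Step 2. What may go wrong: the enal product competes with icosanal for the ylide and is homologated a second time to the dienal, while the sluggish ylide leaves starting aldehyde behind. Fallback: set out from 2 and build the enal by oxidation-state adjustment. Horner–Wadsworth–Emmons olefination with triethyl phosphonoacetate (NaH, THF, 0 °C → rt) gives ethyl (2E)-docos-2-enoate F5. Reduction with i-Bu2AlH (CH2Cl2, −78 → 0 °C) gives (2E)-docos-2-en-1-ol F6. Allylic oxidation with MnO2 in CH2Cl2 rejoins the route at 4.

**Further compounds**

F1 | step 3 | ethyl (4E)-2-azido-3-(methylsulfonyloxy)tetracos-4-enoate | CCCCCCCCCCCCCCCCCCC/C=C/C(OS(C)(=O)=O)C(N=[N+]=[N-])C(=O)OCC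
F2 | step 4 | 1-(1,3-dioxan-2-yl)docosan-3-ol | CCCCCCCCCCCCCCCCCCCC(O)CCC1OCCCO1
F3 | step 4 | 1-(1,3-dioxan-2-yl)docosan-3-one | CCCCCCCCCCCCCCCCCCCC(=O)CCC1OCCCO1
F4 | step 4 | 2-nonadecyl-1H-pyrrole | CCCCCCCCCCCCCCCCCCCc1ccc[nH]1
F5 | step 2 | ethyl (2E)-docos-2-enoate | CCCCCCCCCCCCCCCCCCC/C=C/C(=O)OCC
F6 | step 2 | (2E)-docos-2-en-1-ol | CCCCCCCCCCCCCCCCCCC/C=C/CO
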